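**Plan**

- Retrosynthesis: after removal of the benzyl-type and silyl groups, the naringenin unit is cut at C2''–aryl (back to a chromone), the eriodictyol unit at C2–C3 (ring C, back to an α-aryl α-diazo ketone), and the ketone at C4–C4a (aryllithium plus arylacetaldehyde).
- Forward: a ring-A aryl bromide and a chromone carrying a C8'' acetaldehyde arm (O-allylation, Claisen shift, ozonolysis) are joined and oxidised to the deoxybenzoin; diazo transfer follows; ring C of the eriodictyol unit closes; the chromone is then arylated to complete the naringenin ring; deprotection ends the route.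
- Enabling feature: C2 of the eriodictyol unit is a benzylic carbon on the ring-A oxygen O1, and C3 is α to the C4 ketone and carries the C8'' aryl group. A carbenoid at C3 can therefore insert into an O–CH2 C–H bond of a 3,4-dioxygenated benzyl ether on ring A, making C2–C3 and ring C.
- Stereochemistry: C2 (R) comes from a chiral dirhodium carboxylate choosing between the enantiotopic benzylic hydrogens; C3 (S) from base equilibration to 2,3-trans; C2'' (S) from a chiral palladium pyridine-oxazoline catalyst in the conjugate addition.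

Key step: step 13

Remark: the sense of induction of both chiral catalysts is assigned by analogy with their accepted facial models; if either proves opposite, the mirror-image catalyst is used and nothing else changes.

**Route**

Step 1
Reactants: 1 3,4-bis(benzyloxy)benzaldehyde
Product: 2 3,4-bis(benzyloxy)benzyl alcohol
Conditions: NaBH4, MeOH–THF, 0 °C
Reagents that add atoms: none
Why: Borohydride reduction of an aryl aldehyde to the benzylic alcohol is clean and leaves the benzyl ethers untouched.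

Step 2
Reactants: 2 3,4-bis(benzyloxy)benzyl alcohol
Product: 3 3,4-bis(benzyloxy)benzyl bromide
Conditions: PBr3, Et2O, 0 °C
Reagents that add atoms: phosphorus tribromide, BrP(Br)Br
Why: Bromination of a primary benzylic alcohol with PBr3 (substitution via the phosphite ester) is standard for electron-rich benzyl alcohols, and the bromide is used promptly.

Step 3
Reactants: 4 phloroglucinol; 3 3,4-bis(benzyloxy)benzyl bromide (3.3 equiv)
Product: 5 1,3,5-tris[3,4-bis(benzyloxy)benzyloxy]benzene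
Conditions: 3 (3.3 equiv in all), K2CO3 (4 equiv), DMF, rt → 50 °C
Reagents that add atoms: 3,4-bis(benzyloxy)benzyl bromide (the second and third equivalents of 3), BrCc1ccc(OCc2ccccc2)c(OCc2ccccc2)c1.BrCc1ccc(OCc2ccccc2)c(OCc2ccccc2)c1
Why: In this threefold Williamson etherification each of the three phenoxide oxygens displaces bromide from one molecule of 3, so three equivalents of the bromide are built into 5, and carbonate in a dipolar aprotic solvent favours O- over C-alkylation, as in the preparation of 1,3,5-tribenzyloxybenzene.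

Step 4
Reactants: 5 1,3,5-tris[3,4-bis(benzyloxy)benzyloxy]benzene
Product: 6 2-bromo-1,3,5-tris[3,4-bis(benzyloxy)benzyloxy]benzene
Conditions: NBS (1.0 equiv), CH2Cl2, −78 → 0 °C
Reagents that add atoms: N-bromosuccinimide, O=C1CCC(=O)N1Br
Why: Electrophilic aromatic bromination should occur only on the central ring, whose three equivalent positions are each activated by three alkoxy groups and react far faster than the catechol ether rings.

Step 5
Reactants: 7 5,7-dihydroxy-4H-chromen-4-one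
Product: 8 7-allyloxy-5-hydroxy-4H-chromen-4-one
Conditions: allyl bromide (1.1 equiv), K2CO3, acetone, reflux
Reagents that add atoms: allyl bromide, C=CCBr
Why: Williamson etherification is selective for the acidic 7-OH because the 5-OH is hydrogen-bonded to the C4 carbonyl and reacts only under forcing conditions.

Step 6
Reactants: 8 7-allyloxy-5-hydroxy-4H-chromen-4-one
Product: 9 7-allyloxy-5-benzyloxy-4H-chromen-4-one
Conditions: BnBr, K2CO3, DMF, 60 °C
Reagents that add atoms: benzyl bromide, BrCc1ccccc1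
Why: Under more forcing Williamson conditions the chelated 5-OH is benzylated, which removes the acidic proton and should steer the next step towards C8.

Step 7
Reactants: 9 7-allyloxy-5-benzyloxy-4H-chromen-4-one
Product: 10 8-allyl-5-benzyloxy-7-hydroxy-4H-chromen-4-one
Conditions: PhNEt2, 190 °C
Reagents that add atoms: none
Why: The aromatic Claisen rearrangement of 7-allyloxy benzopyranones is expected to deliver the allyl group mainly to C8 (the C7–C8 bond has the higher double-bond character), with any C6 isomer removed by chromatography.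

Step 8
Reactants: 10 8-allyl-5-benzyloxy-7-hydroxy-4H-chromen-4-one
Product: 11 8-allyl-5-benzyloxy-7-(tert-butyldimethylsilyloxy)-4H-chromen-4-one
Conditions: TBSCl, imidazole, DMF, rt
Reagents that add atoms: tert-butyldimethylsilyl chloride, CC(C)(C)[Si](C)(C)Cl
Why: Silylation protects the phenol with a group that places silicon, not a C–H bond, five atoms from the later carbenoid carbon, so no five-membered insertion can compete in step 13.

Step 9
Reactants: 11 8-allyl-5-benzyloxy-7-(tert-butyldimethylsilyloxy)-4H-chromen-4-one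
Product: 13 2-[5-benzyloxy-7-(tert-butyldimethylsilyloxy)-4-oxo-4H-chromen-8-yl]acetaldehyde, via secondary ozonide 12 (not isolated)
Conditions: O3, CH2Cl2, −78 °C, stopped at first excess; then Me2S, −78 °C → rt; used crude
Reagents that add atoms: ozone, [O-][O+]=O
Why: Ozonolysis with reductive work-up cleaves the electron-rich terminal alkene much faster than the electron-poor pyranone double bond and gives the arylacetaldehyde under anhydrous, neutral conditions.

Step 10
Reactants: 6 2-bromo-1,3,5-tris[3,4-bis(benzyloxy)benzyloxy]benzene; 13 2-[5-benzyloxy-7-(tert-butyldimethylsilyloxy)-4-oxo-4H-chromen-8-yl]acetaldehyde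
Product: 15 racemic 1-{2,4,6-tris[3,4-bis(benzyloxy)benzyloxy]phenyl}-2-[5-benzyloxy-7-(tert-butyldimethylsilyloxy)-4-oxo-4H-chromen-8-yl]ethanol, via aryllithium 14 (not isolated)
Conditions: n-BuLi, THF, −78 °C; then 13, −78 °C; AcOH quench
Reagents that add atoms: none
Why: Bromine–lithium exchange at −78 °C outpaces benzylic deprotonation, and 1,2-addition of the aryllithium to the formyl group should be faster than attack on the vinylogous-ester carbonyl of the pyranone; the new carbinol centre is removed in the next step.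

Step 11
Reactants: 15 racemic 1-{2,4,6-tris[3,4-bis(benzyloxy)benzyloxy]phenyl}-2-[5-benzyloxy-7-(tert-butyldimethylsilyloxy)-4-oxo-4H-chromen-8-yl]ethanol
Product: 16 1-{2,4,6-tris[3,4-bis(benzyloxy)benzyloxy]phenyl}-2-[5-benzyloxy-7-(tert-butyldimethylsilyloxy)-4-oxo-4H-chromen-8-yl]ethanone
Conditions: Dess–Martin periodinane, NaHCO3, CH2Cl2, 0 °C → rt
Reagents that add atoms: none
Why: Buffered Dess–Martin oxidation converts the ionisation-prone, electron-rich benzylic alcohol to the deoxybenzoin without acid, sparing the acid-labile benzylic ethers and the silyl ether.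

Step 12
Reactants: 16 1-{2,4,6-tris[3,4-bis(benzyloxy)benzyloxy]phenyl}-2-[5-benzyloxy-7-(tert-butyldimethylsilyloxy)-4-oxo-4H-chromen-8-yl]ethanone
Product: 17 2-diazo-1-{2,4,6-tris[3,4-bis(benzyloxy)benzyloxy]phenyl}-2-[5-benzyloxy-7-(tert-butyldimethylsilyloxy)-4-oxo-4H-chromen-8-yl]ethanone
Conditions: p-ABSA, DBU, MeCN–CH2Cl2, 0 °C → rt
Reagents that add atoms: 4-acetamidobenzenesulfonyl azide, CC(=O)Nc1ccc(cc1)S(=O)(=O)N=[N+]=[N-]
Why: Regitz diazo transfer works directly on deoxybenzoins because the methylene is activated by both the ketone and the aryl group, and it is the only enolisable position in 16.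

Step 13
Reactants: 17 2-diazo-1-{2,4,6-tris[3,4-bis(benzyloxy)benzyloxy]phenyl}-2-[5-benzyloxy-7-(tert-butyldimethylsilyloxy)-4-oxo-4H-chromen-8-yl]ethanone
Product: 19 (2R,3S)-2-[3,4-bis(benzyloxy)phenyl]-3-[5-benzyloxy-7-(tert-butyldimethylsilyloxy)-4-oxo-4H-chromen-8-yl]-5,7-bis[3,4-bis(benzyloxy)benzyloxy]chroman-4-one, via cis-chromanone 18 (not isolated)
Conditions: Rh2(S-PTTL)4 (dirhodium tetrakis[N-phthaloyl-(S)-tert-leucinate], 2 mol %), toluene, −20 °C → rt; then DBU (0.2 equiv), rt
Reagents that add atoms: none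
Why: The dirhodium carboxylate expels N2 from 17 to give an electrophilic aryl/acyl rhodium carbenoid at the future C3, which inserts into a benzylic O–CH2 C–H bond of an ortho 3,4-bis(benzyloxy)benzyl ether through a concerted, hydride-transfer-like three-centre transition state and so forms C2–C3. The closest known reaction type is the dirhodium-carboxylate-catalysed intramolecular C–H insertion of 2-alkoxyaryl α-diazo ketones into the ether α-C–H bond to give chroman-4-ones, together with enantioselective benzylic-ether insertions of aryl-substituted carbenoids. Ring C closes as a six-membered ring by 1,6-insertion (carbenoid carbon, carbonyl carbon, two ring-A carbons, oxygen, benzylic carbon). C2 is set by the chiral catalyst, which selects one of the two enantiotopic benzylic hydrogens with retention at carbon, and C3, being benzylic and α to the ketone, is then equilibrated by catalytic DBU from the expected kinetic cis isomer 18 to the trans arrangement with both aryl groups equatorial. The step needs insertion to outrun oxonium-ylide formation and to occur at one site only: the targeted C–H is the only one within reach that is both benzylic and α to oxygen and is made strongly hydridic by its dialkoxyphenyl ring, the two ortho ethers are identical, and no position five atoms away bears hydrogen. On the chromone side the silyl ether offers only unactivated Si–CH3 bonds and the pyranone oxygen holds its sp2 C2''–H turned away from the carbenoid.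

Step 14
Reactants: 19 (2R,3S)-trans chromanone from step 13; 20 4-(benzyloxy)phenylboronic acid
Product: 21 (2R,3S)-2-[3,4-bis(benzyloxy)phenyl]-3-[(2S)-5-benzyloxy-2-(4-benzyloxyphenyl)-7-(tert-butyldimethylsilyloxy)-4-oxochroman-8-yl]-5,7-bis[3,4-bis(benzyloxy)benzyloxy]chroman-4-one
Conditions: Pd(OCOCF3)2 (10 mol %), (R)-t-BuPyOx (12 mol %), NH4PF6, H2O, ClCH2CH2Cl, 60 °C
Reagents that add atoms: none
Why: Palladium-catalysed asymmetric conjugate addition of arylboronic acids to chromones is an established route to flavanones; the aryl–palladium species adds to C2'' of the only enone present, protonolysis by water releases the ketone, and the tert-butyl group of the ligand controls the face so that C2'' should be S, far from and independent of the ring-C stereocentres.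

Step 15
Reactants: 21 silyl-protected biflavanone from step 14
Product: 22 (2R,3S)-2-[3,4-bis(benzyloxy)phenyl]-3-[(2S)-5-benzyloxy-2-(4-benzyloxyphenyl)-7-hydroxy-4-oxochroman-8-yl]-5,7-bis[3,4-bis(benzyloxy)benzyloxy]chroman-4-one
Conditions: TBAF, AcOH (1:1), THF, 0 °C
Reagents that add atoms: none
Why: Fluoride cleaves the aryl silyl ether, and the acetic acid buffer keeps the medium from becoming basic enough to enolise either flavanone and open it by retro-oxa-Michael reaction.

Step 16
Reactants: 22 phenol from step 15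
Product: 23 (2R,3S)-2-(3,4-dihydroxyphenyl)-5,7-dihydroxy-3-[(2S)-5,7-dihydroxy-2-(4-hydroxyphenyl)-4-oxochroman-8-yl]chroman-4-one (CNP0105436.2)
Conditions: H2 (1 atm), 10% Pd/C, THF–MeOH, rt
Reagents that add atoms: none
Why: Hydrogenolysis cleaves all ten benzylic ether C–O bonds (the two 3,4-bis(benzyloxy)benzyl ethers leave as 4-methylcatechol), while under these mild neutral conditions the ring C2–O bonds, the ketones and the three stereocentres should remain intact.

**Compound list**

1 | 3,4-bis(benzyloxy)benzaldehyde | O=Cc1ccc(OCc2ccccc2)c(OCc2ccccc2)c1 | starting material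
2 | 3,4-bis(benzyloxy)benzyl alcohol | OCc1ccc(OCc2ccccc2)c(OCc2ccccc2)c1 | intermediate
3 | 3,4-bis(benzyloxy)benzyl bromide | BrCc1ccc(OCc2ccccc2)c(OCc2ccccc2)c1 | intermediate
4 | phloroglucinol | Oc1cc(O)cc(O)c1 | starting material
5 | 1,3,5-tris[3,4-bis(benzyloxy)benzyloxy]benzene | c1c(OCc2ccc(OCc3ccccc3)c(OCc3ccccc3)c2)cc(OCc2ccc(OCc3ccccc3)c(OCc3ccccc3)c2)cc1OCc1ccc(OCc2ccccc2)c(OCc2ccccc2)c1 | intermediate
6 | 2-bromo-1,3,5-tris[3,4-bis(benzyloxy)benzyloxy]benzene | Brc1c(OCc2ccc(OCc3ccccc3)c(OCc3ccccc3)c2)cc(OCc2ccc(OCc3ccccc3)c(OCc3ccccc3)c2)cc1OCc1ccc(OCc2ccccc2)c(OCc2ccccc2)c1 | intermediate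
7 | 5,7-dihydroxy-4H-chromen-4-one (5,7-dihydroxychromone) | O=c1ccoc2cc(O)cc(O)c12 | starting material
8 | 7-allyloxy-5-hydroxy-4H-chromen-4-one | C=CCOc1cc(O)c2c(=O)ccoc2c1 | intermediate
9 | 7-allyloxy-5-benzyloxy-4H-chromen-4-one | C=CCOc1cc(OCc2ccccc2)c2c(=O)ccoc2c1 | intermediate
10 | 8-allyl-5-benzyloxy-7-hydroxy-4H-chromen-4-one | C=CCc1c(O)cc(OCc2ccccc2)c2c(=O)ccoc12 | intermediate
11 | 8-allyl-5-benzyloxy-7-(tert-butyldimethylsilyloxy)-4H-chromen-4-one | C=CCc1c(O[Si](C)(C)C(C)(C)C)cc(OCc2ccccc2)c2c(=O)ccoc12 | intermediate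
12 | secondary ozonide of 11, 5-benzyloxy-7-(tert-butyldimethylsilyloxy)-8-(1,2,4-trioxolan-3-ylmethyl)-4H-chromen-4-one (ring carbon racemic) | C1OOC(Cc2c(O[Si](C)(C)C(C)(C)C)cc(OCc3ccccc3)c3c(=O)ccoc23)O1 | intermediate (not isolated)
13 | 2-[5-benzyloxy-7-(tert-butyldimethylsilyloxy)-4-oxo-4H-chromen-8-yl]acetaldehyde | O=CCc1c(O[Si](C)(C)C(C)(C)C)cc(OCc2ccccc2)c2c(=O)ccoc12 | intermediate
14 | 2,4,6-tris[3,4-bis(benzyloxy)benzyloxy]phenyllithium | [Li]c1c(OCc2ccc(OCc3ccccc3)c(OCc3ccccc3)c2)cc(OCc2ccc(OCc3ccccc3)c(OCc3ccccc3)c2)cc1OCc1ccc(OCc2ccccc2)c(OCc2ccccc2)c1 | intermediate (not isolated)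
15 | racemic 1-{2,4,6-tris[3,4-bis(benzyloxy)benzyloxy]phenyl}-2-[5-benzyloxy-7-(tert-butyldimethylsilyloxy)-4-oxo-4H-chromen-8-yl]ethanol | OC(Cc1c(O[Si](C)(C)C(C)(C)C)cc(OCc2ccccc2)c2c(=O)ccoc12)c1c(OCc2ccc(OCc3ccccc3)c(OCc3ccccc3)c2)cc(OCc2ccc(OCc3ccccc3)c(OCc3ccccc3)c2)cc1OCc1ccc(OCc2ccccc2)c(OCc2ccccc2)c1 | intermediate
16 | 1-{2,4,6-tris[3,4-bis(benzyloxy)benzyloxy]phenyl}-2-[5-benzyloxy-7-(tert-butyldimethylsilyloxy)-4-oxo-4H-chromen-8-yl]ethanone | O=C(Cc1c(O[Si](C)(C)C(C)(C)C)cc(OCc2ccccc2)c2c(=O)ccoc12)c1c(OCc2ccc(OCc3ccccc3)c(OCc3ccccc3)c2)cc(OCc2ccc(OCc3ccccc3)c(OCc3ccccc3)c2)cc1OCc1ccc(OCc2ccccc2)c(OCc2ccccc2)c1 | intermediate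
17 | 2-diazo-1-{2,4,6-tris[3,4-bis(benzyloxy)benzyloxy]phenyl}-2-[5-benzyloxy-7-(tert-butyldimethylsilyloxy)-4-oxo-4H-chromen-8-yl]ethanone | [N-]=[N+]=C(c1c(O[Si](C)(C)C(C)(C)C)cc(OCc2ccccc2)c2c(=O)ccoc12)C(=O)c1c(OCc2ccc(OCc3ccccc3)c(OCc3ccccc3)c2)cc(OCc2ccc(OCc3ccccc3)c(OCc3ccccc3)c2)cc1OCc1ccc(OCc2ccccc2)c(OCc2ccccc2)c1 | intermediate (key-step precursor)
18 | (2R,3R)-2-[3,4-bis(benzyloxy)phenyl]-3-[5-benzyloxy-7-(tert-butyldimethylsilyloxy)-4-oxo-4H-chromen-8-yl]-5,7-bis[3,4-bis(benzyloxy)benzyloxy]chroman-4-one (2,3-cis) | O=C1c2c(OCc3ccc(OCc4ccccc4)c(OCc4ccccc4)c3)cc(OCc3ccc(OCc4ccccc4)c(OCc4ccccc4)c3)cc2O[C@@H](c2ccc(OCc3ccccc3)c(OCc3ccccc3)c2)[C@H]1c1c(O[Si](C)(C)C(C)(C)C)cc(OCc2ccccc2)c2c(=O)ccoc12 | intermediate (not isolated)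
19 | (2R,3S)-2-[3,4-bis(benzyloxy)phenyl]-3-[5-benzyloxy-7-(tert-butyldimethylsilyloxy)-4-oxo-4H-chromen-8-yl]-5,7-bis[3,4-bis(benzyloxy)benzyloxy]chroman-4-one (2,3-trans) | O=C1c2c(OCc3ccc(OCc4ccccc4)c(OCc4ccccc4)c3)cc(OCc3ccc(OCc4ccccc4)c(OCc4ccccc4)c3)cc2O[C@@H](c2ccc(OCc3ccccc3)c(OCc3ccccc3)c2)[C@@H]1c1c(O[Si](C)(C)C(C)(C)C)cc(OCc2ccccc2)c2c(=O)ccoc12 | intermediate (key-step product)
20 | 4-(benzyloxy)phenylboronic acid | OB(O)c1ccc(OCc2ccccc2)cc1 | starting material
21 | (2R,3S)-2-[3,4-bis(benzyloxy)phenyl]-3-[(2S)-5-benzyloxy-2-(4-benzyloxyphenyl)-7-(tert-butyldimethylsilyloxy)-4-oxochroman-8-yl]-5,7-bis[3,4-bis(benzyloxy)benzyloxy]chroman-4-one | O=C1C[C@@H](c2ccc(OCc3ccccc3)cc2)Oc2c1c(OCc1ccccc1)cc(O[Si](C)(C)C(C)(C)C)c2[C@@H]1C(=O)c2c(OCc3ccc(OCc4ccccc4)c(OCc4ccccc4)c3)cc(OCc3ccc(OCc4ccccc4)c(OCc4ccccc4)c3)cc2O[C@H]1c1ccc(OCc2ccccc2)c(OCc2ccccc2)c1 | intermediate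
22 | (2R,3S)-2-[3,4-bis(benzyloxy)phenyl]-3-[(2S)-5-benzyloxy-2-(4-benzyloxyphenyl)-7-hydroxy-4-oxochroman-8-yl]-5,7-bis[3,4-bis(benzyloxy)benzyloxy]chroman-4-one | O=C1C[C@@H](c2ccc(OCc3ccccc3)cc2)Oc2c1c(OCc1ccccc1)cc(O)c2[C@@H]1C(=O)c2c(OCc3ccc(OCc4ccccc4)c(OCc4ccccc4)c3)cc(OCc3ccc(OCc4ccccc4)c(OCc4ccccc4)c3)cc2O[C@H]1c1ccc(OCc2ccccc2)c(OCc2ccccc2)c1 | intermediate
23 | (2R,3S)-2-(3,4-dihydroxyphenyl)-5,7-dihydroxy-3-[(2S)-5,7-dihydroxy-2-(4-hydroxyphenyl)-4-oxochroman-8-yl]chroman-4-one | O=C1C[C@@H](c2ccc(O)cc2)Oc2c1c(O)cc(O)c2[C@@H]1C(=O)c2c(O)cc(O)cc2O[C@H]1c1ccc(O)c(O)c1 | target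

**Step count and risks**

Total steps: 16. Longest linear sequence: 12 steps (7 to 23, steps 5–16).

Most likely to fail, in order:

1. Step 13. The ortho ether oxygen may capture the carbenoid as an oxonium ylide, followed by a 1,2-shift of the benzyl group, faster than C–H insertion; or the catalyst may discriminate poorly between the two enantiotopic hydrogens. The fallback sets out from 16 and returns at 21. Chelation-controlled cleavage of one of the two carbonyl-flanking benzylic ethers with MgBr2·OEt2 (toluene–Et2O, rt) should give the 2-hydroxyaryl ketone F1. Condensation of F1 with aldehyde 1 (piperidine, toluene, 80 °C) is a Knoevenagel condensation followed by oxa-Michael closure, the classical 2-aryl-isoflavanone synthesis. It should give the 2,3-trans chromanone as a racemate, that is 19 together with its (2S,3R)-enantiomer F2; any chromone opened by the amine recloses on acidic work-up. The pair is taken through step 14, where the catalyst sets C2'' as S in both, and 21 is separated by chromatography from the (2S,3R,2''S)-diastereomer F3.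

2. Step 14. Carbopalladation of the electron-rich, crowded chromone may be slower than protodeboronation of the boronic acid, or the stereocentres of ring C may oppose the catalyst and erode facial selectivity. The fallback sets out from 16 and returns at 21: the arylation is moved ahead of ring-C closure and to rhodium catalysis. Ketone 16, which has no stereocentre, is treated with 20 under [Rh(OH)(cod)]2 and an electron-poor chiral bisphosphine of the MeO-BIPHEP family (toluene, rt) to give the (2S)-flavanone ketone F4. Diazo transfer as in step 12 gives the diazo ketone F5. The conditions of step 13 then give the cis insertion product F6 and, after DBU equilibration, 21. The flavanone C2''–H of F5 is held by its ring on the far side of O1'' and cannot be reached by the carbenoid.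

3. Step 10. Proton transfer from the enolisable arylacetaldehyde to the basic aryllithium, or attack of the aryllithium on the pyranone, may outrun addition to the formyl group. The fallback sets out from 13 and returns at 16. Pinnick oxidation of 13 (NaClO2, NaH2PO4, 2-methyl-2-butene, t-BuOH–H2O) gives the arylacetic acid F7. Its mixed anhydride with trifluoroacetic anhydride acylates arene 5 (Friedel–Crafts acylation, CH2Cl2, 0 °C, short contact time to spare the acid-labile benzylic ethers) and gives ketone 16 directly, with no organometallic reagent and no separate oxidation.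

Further compounds
F1 | step 13 | 1-{2-hydroxy-4,6-bis[3,4-bis(benzyloxy)benzyloxy]phenyl}-2-[5-benzyloxy-7-(tert-butyldimethylsilyloxy)-4-oxo-4H-chromen-8-yl]ethanone | O=C(Cc1c(O[Si](C)(C)C(C)(C)C)cc(OCc2ccccc2)c2c(=O)ccoc12)c1c(O)cc(OCc2ccc(OCc3ccccc3)c(OCc3ccccc3)c2)cc1OCc1ccc(OCc2ccccc2)c(OCc2ccccc2)c1
F2 | step 13 | (2S,3R)-enantiomer of 19 | O=C1c2c(OCc3ccc(OCc4ccccc4)c(OCc4ccccc4)c3)cc(OCc3ccc(OCc4ccccc4)c(OCc4ccccc4)c3)cc2O[C@H](c2ccc(OCc3ccccc3)c(OCc3ccccc3)c2)[C@H]1c1c(O[Si](C)(C)C(C)(C)C)cc(OCc2ccccc2)c2c(=O)ccoc12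
F3 | step 13 | (2S,3R,2''S)-diastereomer of 21 | O=C1C[C@@H](c2ccc(OCc3ccccc3)cc2)Oc2c1c(OCc1ccccc1)cc(O[Si](C)(C)C(C)(C)C)c2[C@H]1C(=O)c2c(OCc3ccc(OCc4ccccc4)c(OCc4ccccc4)c3)cc(OCc3ccc(OCc4ccccc4)c(OCc4ccccc4)c3)cc2O[C@@H]1c1ccc(OCc2ccccc2)c(OCc2ccccc2)c1
F4 | step 14 | 1-{2,4,6-tris[3,4-bis(benzyloxy)benzyloxy]phenyl}-2-[(2S)-5-benzyloxy-2-(4-benzyloxyphenyl)-7-(tert-butyldimethylsilyloxy)-4-oxochroman-8-yl]ethanone | O=C1C[C@@H](c2ccc(OCc3ccccc3)cc2)Oc2c1c(OCc1ccccc1)cc(O[Si](C)(C)C(C)(C)C)c2CC(=O)c1c(OCc2ccc(OCc3ccccc3)c(OCc3ccccc3)c2)cc(OCc2ccc(OCc3ccccc3)c(OCc3ccccc3)c2)cc1OCc1ccc(OCc2ccccc2)c(OCc2ccccc2)c1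
F5 | step 14 | 2-diazo-1-{2,4,6-tris[3,4-bis(benzyloxy)benzyloxy]phenyl}-2-[(2S)-5-benzyloxy-2-(4-benzyloxyphenyl)-7-(tert-butyldimethylsilyloxy)-4-oxochroman-8-yl]ethanone | O=C1C[C@@H](c2ccc(OCc3ccccc3)cc2)Oc2c1c(OCc1ccccc1)cc(O[Si](C)(C)C(C)(C)C)c2C(=[N+]=[N-])C(=O)c1c(OCc2ccc(OCc3ccccc3)c(OCc3ccccc3)c2)cc(OCc2ccc(OCc3ccccc3)c(OCc3ccccc3)c2)cc1OCc1ccc(OCc2ccccc2)c(OCc2ccccc2)c1
F6 | step 14 | (2R,3R,2''S)-2,3-cis isomer of 21 | O=C1C[C@@H](c2ccc(OCc3ccccc3)cc2)Oc2c1c(OCc1ccccc1)cc(O[Si](C)(C)C(C)(C)C)c2[C@H]1C(=O)c2c(OCc3ccc(OCc4ccccc4)c(OCc4ccccc4)c3)cc(OCc3ccc(OCc4ccccc4)c(OCc4ccccc4)c3)cc2O[C@H]1c1ccc(OCc2ccccc2)c(OCc2ccccc2)c1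
F7 | step 10 | 2-[5-benzyloxy-7-(tert-butyldimethylsilyloxy)-4-oxo-4H-chromen-8-yl]acetic acid | OC(=O)Cc1c(O[Si](C)(C)C(C)(C)C)cc(OCc2ccccc2)c2c(=O)ccoc12
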